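Ring C of the target (CNP0273977.0, compound 36) is built by a cyclobutenone–siloxyalkyne benzannulation in step 7; the full route is 17 steps with a longest linear sequence of 14. Nothing here has been run; every outcome is an expectation.

Shorthand used throughout: ArO = 3,4,5-trimethoxy-2-(3,4,5-trimethoxyphenoxy)phenoxy, the permethylated D–E unit bound through the oxygen on D1. Atom labels: ring C carries O–ring B on C1 and O–ring D on C4; ring B carries O–ring A on B1 and O–ring C on B6; ring D carries O–ring C on D1 and O–ring E on D2.

## Analysis of the target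

Compound 36 is an open chain of five benzene rings, A–B–C–D–E, joined only by four diaryl ether bonds and carrying fourteen free phenolic hydroxyls. It has no stereocentre and no ring other than the five arenes. Ring A is a 2,4,6-trihydroxyphenyl ether and ring E a 3,4,5-trihydroxyphenyl ether. Rings B and D are pentaoxygenated, each with two neighbouring aryloxy groups (B1/B6 and D1/D2) beside a pyrogallol triad. The central ring C is a benzene-1,3,4,5-tetrol in which O1 is bound to ring B, O4 to ring D, and O3 and O5 are free. The pyrogallol and phloroglucinol units are oxidised by air, above all under base, so every hydroxyl has to stay masked until a final, non-oxidative unmasking. The difficulty is twofold: all rings are electron-rich, so the ether bonds cannot be made by ordinary nucleophilic aromatic substitution, and the C4–O–D1 ether is flanked by three ortho oxygen substituents (on C3, C5 and D2); in addition, the four chemically similar oxygens of ring C must take up two different aryl groups at defined positions. The plan rests on ring C: it is built, not derivatised, from four carbons (C3 to C6) of a four-membered ketone that already holds the O4–ring D ether and from two carbons (C1, C2) of an oxygenated alkyne, so its four oxygens are different from the moment the ring exists.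

## Retrosynthetic reasoning

**36 from 35.** The last disconnection removes only alkyl groups: the twelve O–methyl and two O–ethyl bonds of 35 are cut in one Lewis-acid dealkylation. Alkyl ethers are the masks because they survive organolithium, fluoride, peracid and copper chemistry, and because the air-sensitive polyphenol then appears once, at the end, under acidic conditions. The diaryl ether bonds are inert to this cleavage.

**35 from 27 and 33.** The bond between C1 of ring C and the oxygen on B6 is cut next, which divides the pentamer into a three-ring and a two-ring half. The oxygen of 33 sits between an aryloxy and a methoxy group and is a poor partner for metal-catalysed coupling, but a good nucleophile towards an aryne. Silyl triflate 27 releases aryne 34 (C1≡C2 of ring C). The ethoxy group on C3, next to the triple bond, steers the phenoxide to C1, and the carbon that loses silicon ends as C2–H.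

**27 from 20.** The ortho-silyl triflate is traced to phenol 20 through carbamate 21. The carbamate directs lithiation to the position between itself and an ethoxy group (25, through 22, 23 and 24) and is then exchanged for triflate in one flask (through 26). Because ring C of 20 carries two identical ethoxy groups, its two ortho positions are equivalent and no regiochemical question arises.

**20 from 18.** Phenol 20 comes from silyl ether 19 by fluoride, and 19 from phenol 18 by O-ethylation. Here the differentiation created in the key step is used: O3 is capped and O1 alone is set free. Ethyl, not methyl, is chosen for the cap so that ring C becomes symmetric.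

**18 from 12 and 13 (key disconnection).** Ring C is taken apart into four carbons of cyclobutenone 12 and the two carbons of siloxyalkyne 13. From 12 come C3 (the ketone), C4 (bearing the ether to ring D), C5 (the ethyl enol ether) and C6; from 13 come C1 with its silyloxy group and C2. Cutting here, and not at an aryl–oxygen bond of ring C, avoids any substitution at C4, which is flanked by two oxygenated carbons and would have to accept an ortho-substituted phenol. The forward cascade has to form C2–C3 and C1–C6 with the right orientation of the alkyne and then aromatise. It should deliver O1, O3, O4 and O5 as silyl ether, free phenol, aryl ether and ethyl ether.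

**12 from 9 and 10.** The cyclobutenone is cut across the ring into aryloxyketene 11 and ethoxyacetylene 10; the ketene is generated from acid chloride 9. The hindered C4–O–D1 bond of the target is thereby reduced to the sp3 C–O bond of an aryloxyacetic acid: 9 comes from acid 8, and 8 from phenol 6 and bromoacetic acid 7 by plain O-alkylation.

**6 from 2 and 3.** Phenol 6 is traced to aldehyde 4 through formate 5. The formyl group first activates the neighbouring carbon for ether formation and is then converted into the D1 hydroxyl. Aldehyde 4 is cut at the D2–O bond into bromoaldehyde 2 and phenol 3, and 2 comes from aldehyde 1 by bromination. Three dependable steps are preferred here to a ring synthesis, so that the risk of the route stays in the key step.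

**33 from 29 and 30.** The A–B phenol 33 follows the same logic with the substituents in the other order: aldehyde 31 (through formate 32) from bromoaldehyde 29 and phenol 30, and 29 from the symmetric bromide 28 by formylation next to bromine.

## Alternatives that were turned down

**Alternative 1:** The central hydroxyl of each pyrogallol triad (O4 of rings B, D and E) is traced back to a formyl group. The chain would be assembled as trialdehyde A2; one peracid treatment turns the three formyl groups into formates by aryl migration, and methanolysis gives tris-phenol A1, which needs only the final dealkylation.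
- For it: each formyl group does two jobs. It activates a halide para to it for ether formation at B1, D1 and E1, and it later becomes the missing oxygen. Every reaction type is classical, and the same oxidation is used on a small scale in steps 3 and 15 of the chosen route.
- Against it: para-activation does not help the B6–O–C1 bond, where neither carbon is activated and both partners are hindered. The hindered C4 oxygen of ring C would still have to act as a nucleophile. Three oxidations must all succeed in one molecule whose rings A and C are as electron-rich as the migrating rings and open to peracid hydroxylation.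
- Comparison: on precedent, and probably on step count, A1 is the stronger plan. The chosen strategy offers in its place an ether at C4 that arrives preformed through a ketene, an aryne coupling for C1 that tolerates hindrance, and ring C oxygens that never need to be told apart after the fact.

**Alternative 2:** Ring D is made from a squaric ester. Cyclobutenone A4 is heated; it opens to a dienylketene whose ketene carbon bonds to the terminal vinyl carbon (D1–D6), giving phenol A3, which is the same compound as 6.
- For it: the squarate carbons deliver contiguous oxygens with complete positional control, and the D2–O–ring E ether is put in by addition–elimination on the squarate, so no copper coupling next to two ortho substituents is needed. On that one bond it is stronger than step 2 of the chosen route.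
- Against it: the pericyclic step is spent on a fragment that three classical steps also reach. A4 requires regioselective addition of a lithiated enol ether to an unsymmetrical squarate and O-methylation of a tertiary alkoxide. The real problem, the hindered and undifferentiated ring C, is left untouched.
- Comparison: it could serve as another source of 6, but it cannot replace the key step, because the chosen strategy places its ring synthesis where classical ether chemistry is weakest.

**Alternative 3:** The same benzannulation is used at the chain end. The ethynyl ether A6 of the A–D tetramer (made from the tetramer phenol by the dichlorovinyl ether route) is heated with cyclobutenone A7, forming E2–E3 and E1–E6 and giving pentamer A5.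
- For it: the pentamer is completed in a single late step, and aryl ynol ethers are easy to prepare.
- Against it: ring E is the simplest ring of the target and is available as phenol 3, so building it spends the key step on the easiest problem. The tetramer, with ring C and its hindered ethers, must already exist. Making the ynol ether requires butyllithium on a substrate with many methoxy-flanked ring positions. An aryloxyalkyne is a weaker ketene partner than a siloxyalkyne. A5 ends with three kinds of protecting group on ring E for no gain.
- Comparison: the reaction type is equally well founded in both plans. The chosen strategy uses it on the central ring, where it solves the hindered C4–O bond and the oxygen differentiation at once.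

Key step: step 7

Assumption: (triisopropylsilyloxy)acetylene 13 is treated as a purchasable reagent (a known, distillable silyl ynol ether); methyl and ethyl aryl ethers are treated as equivalent masks because both are cleaved in step 17.

## Route

**Step 1**
Reactants: 1 3,4,5-trimethoxybenzaldehyde
Product: 2 2-bromo-3,4,5-trimethoxybenzaldehyde
Conditions: NBS, MeCN, rt
Reagents that add atoms: N-bromosuccinimide, O=C1CCC(=O)N1Br
Why: Electrophilic aromatic bromination; the two free positions are equivalent, each activated by an ortho and a para methoxy group, and the aldehyde plus the first bromine hold back a second substitution.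

**Step 2**
Reactants: 2 2-bromo-3,4,5-trimethoxybenzaldehyde; 3 3,4,5-trimethoxyphenol
Product: 4 3,4,5-trimethoxy-2-(3,4,5-trimethoxyphenoxy)benzaldehyde
Conditions: CuI (10 mol%), picolinic acid (20 mol%), K3PO4, DMSO, 90 °C
Reagents that add atoms: none
Why: Ullmann-type copper-catalysed C–O coupling; the ortho-formyl group speeds up replacement of the bromide and the picolinate system tolerates ortho substituents, the same bond type being the classical entry to ethers of 2-halo-3,4,5-trialkoxybenzoyl compounds.

**Step 3**
Reactants: 4 3,4,5-trimethoxy-2-(3,4,5-trimethoxyphenoxy)benzaldehyde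
Product: 6 3,4,5-trimethoxy-2-(3,4,5-trimethoxyphenoxy)phenol, via aryl formate 5 (not isolated)
Conditions: mCPBA, NaHCO3, CH2Cl2, 0 °C → rt; then K2CO3, MeOH, rt
Reagents that add atoms: 3-chloroperbenzoic acid, O=C(OO)c1cccc(Cl)c1
Why: Baeyer–Villiger (Dakin-type) oxidation; in the Criegee intermediate the aryl group, which carries ortho-aryloxy and para-methoxy donors, migrates in preference to hydrogen, and mild methanolysis of formate 5 frees the phenol without touching the ethers.

**Step 4**
Reactants: 6 3,4,5-trimethoxy-2-(3,4,5-trimethoxyphenoxy)phenol; 7 bromoacetic acid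
Product: 8 2-(ArO)acetic acid
Conditions: NaH (2.5 equiv), THF–DMF, 0 → 60 °C; then aq. HCl
Reagents that add atoms: none
Why: Williamson ether synthesis; the phenoxide displaces bromide from sodium bromoacetate at a primary carbon, which is insensitive to the ortho-aryloxy group.

**Step 5**
Reactants: 8 2-(ArO)acetic acid
Product: 9 2-(ArO)acetyl chloride
Conditions: (COCl)2, DMF (cat.), CH2Cl2, 0 °C → rt; concentrated and used crude
Reagents that add atoms: oxalyl chloride, O=C(Cl)C(=O)Cl
Why: Acid chloride formation through the Vilsmeier-type chloroiminium catalyst; no Lewis acid is present, so ring closure of the acid chloride onto the electron-rich ring D is not expected at this temperature.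

**Step 6**
Reactants: 9 2-(ArO)acetyl chloride; 10 ethoxyacetylene
Product: 12 racemic 4-(ArO)-3-ethoxycyclobut-2-en-1-one, via aryloxyketene 11 (not isolated)
Conditions: 10 (3 equiv), Et3N (slow addition), CH2Cl2, 0 °C → rt
Reagents that add atoms: none
Why: Dehydrochlorination gives ketene 11, which undergoes the known (2+2) cycloaddition of ketenes with ethoxyacetylene; the nucleophilic CH carbon of the ynol ether bonds to the ketene carbonyl carbon, so ethoxy ends on C3 and aryloxy on C4. The new stereocentre C4 is formed racemic and is destroyed in step 7.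

**Step 7**
Reactants: 12 racemic 4-(ArO)-3-ethoxycyclobut-2-en-1-one; 13 (triisopropylsilyloxy)acetylene
Product: 18 2-(ArO)-3-ethoxy-5-(triisopropylsilyloxy)phenol, via vinylketene 14 (not isolated), via vinylcyclobutenone 15 (not isolated), via dienylketene 16 (not isolated), via cyclohexadienone 17 (not isolated)
Conditions: 13 (2 equiv), toluene, 80 → 110 °C, Ar
Reagents that add atoms: none
Why: Heating opens 12 by conrotatory 4π cleavage of the bond between the carbonyl carbon and the aryloxy-bearing carbon, the oxygen donor turning outward, to give (Z)-vinylketene 14. The nucleophilic CH carbon of 13 attacks the ketene carbonyl carbon and the (2+2) adduct 15 forms; these are the ring C bonds C2–C3 and C1–C6. 15 opens (4π) to dienylketene 16, which closes ring C by a thermally allowed disrotatory 6π electrocyclisation, and dienone 17 tautomerises to phenol 18. The closest known reaction type is the Danheiser benzannulation of cyclobutenones with siloxyalkynes to resorcinol monosilyl ethers, which is established for 4-alkyl and 3-silyloxy cyclobutenones. No stereocentre is created, and the one in 12 is lost on aromatisation. The step needs one selectivity, the orientation of the ketene–alkyne cycloaddition; the polarisation of the ynol ether secures it and places the silyloxy group para to the aryloxy group and meta to the new hydroxyl. The four oxygens of ring C thus emerge as aryl ether (O4), ethyl ether (O5), silyl ether (O1) and free phenol (O3).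

**Step 8**
Reactants: 18 2-(ArO)-3-ethoxy-5-(triisopropylsilyloxy)phenol
Product: 19 [4-(ArO)-3,5-diethoxyphenoxy]triisopropylsilane
Conditions: EtI, K2CO3, acetone, 50 °C
Reagents that add atoms: iodoethane, CCI
Why: Williamson ether synthesis on the only free phenol; ethyl is chosen so that ring C carries two identical alkoxy groups and becomes symmetric, and the hindered aryl triisopropylsilyl ether withstands K2CO3 in acetone.

**Step 9**
Reactants: 19 [4-(ArO)-3,5-diethoxyphenoxy]triisopropylsilane
Product: 20 4-(ArO)-3,5-diethoxyphenol
Conditions: Bu4NF, THF, 0 °C; then H2O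
Reagents that add atoms: none
Why: Fluoride cleavage of the aryl silyl ether, driven by the Si–F bond; alkyl and diaryl ethers are untouched, so O1 alone is set free.

**Step 10**
Reactants: 20 4-(ArO)-3,5-diethoxyphenol
Product: 21 4-(ArO)-3,5-diethoxyphenyl N-isopropylcarbamate
Conditions: i-PrNCO, Et3N (cat.), CH2Cl2, rt
Reagents that add atoms: isopropyl isocyanate, CC(C)N=C=O
Why: Base-catalysed addition of the phenol to the isocyanate; the N-isopropyl carbamate is a strong director for ortho-lithiation and can later be removed by mild base through elimination to the isocyanate.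

**Step 11**
Reactants: 21 4-(ArO)-3,5-diethoxyphenyl N-isopropylcarbamate
Product: 25 4-(ArO)-3,5-diethoxy-2-(trimethylsilyl)phenyl N-isopropylcarbamate, via N-silyl carbamate 22 (not isolated), via aryllithium 23 (not isolated), via N-silyl ortho-silyl carbamate 24 (not isolated)
Conditions: TBSOTf, TMEDA, Et2O, 0 °C → rt; n-BuLi, TMEDA, −78 °C; Me3SiCl, −78 °C → rt; aq. NaHSO4
Reagents that add atoms: chlorotrimethylsilane, C[Si](C)(C)Cl
Why: Directed ortho-metalation; after N-silylation in the flask the carbamate directs n-BuLi to the ring C position between the carbamate oxygen and an ethoxy group, the most acidic site of the molecule, and Me3SiCl traps 23. Ring C is symmetric, so both ortho positions give the same product, and the acidic work-up removes the N-silyl group of 24.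

**Step 12**
Reactants: 25 4-(ArO)-3,5-diethoxy-2-(trimethylsilyl)phenyl N-isopropylcarbamate
Product: 27 4-(ArO)-3,5-diethoxy-2-(trimethylsilyl)phenyl trifluoromethanesulfonate, via silylphenol 26 (not isolated)
Conditions: DBU, Et2NH, MeCN, 40 °C; then PhNTf2, rt
Reagents that add atoms: N-phenylbis(trifluoromethanesulfonimide), O=S(=O)(N(c1ccccc1)S(=O)(=O)C(F)(F)F)C(F)(F)F
Why: DBU removes the carbamate N–H and the phenoxide leaves (E1cB), diethylamine scavenges the isocyanate, and the phenoxide of 26 is triflated in the same flask; this is the established one-pot conversion of ortho-silyl aryl carbamates into aryne precursors.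

**Step 13**
Reactants: 28 5-bromo-1,2,3-trimethoxybenzene
Product: 29 6-bromo-2,3,4-trimethoxybenzaldehyde
Conditions: Cl2CHOMe, TiCl4, CH2Cl2, −10 → 0 °C; then ice, aq. HCl
Reagents that add atoms: dichloromethyl methyl ether, COC(Cl)Cl; water, O
Why: Rieche formylation; the two free positions of symmetric 28 are equivalent, each ortho to one and para to another methoxy group, so a single aldehyde should form, as with the analogous 3,4,5-trimethoxytoluene. Low temperature limits loss of the methyl group ortho to the new carbonyl.

**Step 14**
Reactants: 29 6-bromo-2,3,4-trimethoxybenzaldehyde; 30 2,4,6-trimethoxyphenol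
Product: 31 2,3,4-trimethoxy-6-(2,4,6-trimethoxyphenoxy)benzaldehyde
Conditions: CuI (10 mol%), picolinic acid (20 mol%), K3PO4, DMSO, 90 °C
Reagents that add atoms: none
Why: Ullmann-type copper-catalysed C–O coupling; the bromide has a single ortho neighbour, the activating formyl group, which offsets the two ortho-methoxy groups of the electron-rich phenol.

**Step 15**
Reactants: 31 2,3,4-trimethoxy-6-(2,4,6-trimethoxyphenoxy)benzaldehyde
Product: 33 2,3,4-trimethoxy-6-(2,4,6-trimethoxyphenoxy)phenol, via aryl formate 32 (not isolated)
Conditions: mCPBA, NaHCO3, CH2Cl2, 0 °C → rt; then K2CO3, MeOH, rt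
Reagents that add atoms: 3-chloroperbenzoic acid, O=C(OO)c1cccc(Cl)c1
Why: Baeyer–Villiger (Dakin-type) oxidation; the aryl group with two ortho and one para oxygen donors migrates readily, and methanolysis of formate 32 gives the phenol.

**Step 16**
Reactants: 27 4-(ArO)-3,5-diethoxy-2-(trimethylsilyl)phenyl trifluoromethanesulfonate; 33 2,3,4-trimethoxy-6-(2,4,6-trimethoxyphenoxy)phenol
Product: 35 1,3-diethoxy-2-(ArO)-5-[2,3,4-trimethoxy-6-(2,4,6-trimethoxyphenoxy)phenoxy]benzene, via aryne 34 (not isolated)
Conditions: 33 (1.5 equiv), CsF, MeCN, rt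
Reagents that add atoms: none
Why: Fluoride-induced 1,2-elimination of 27 gives aryne 34, and the phenoxide of 33 adds to C1, the aryne carbon remote from the neighbouring ethoxy group, because the inductively withdrawing alkoxy group polarises the aryne and stabilises the developing charge on C2; protonation completes the O-arylation. Arynes accept hindered phenoxides that are poor partners in metal-catalysed couplings.

**Step 17**
Reactants: 35 1,3-diethoxy-2-(ArO)-5-[2,3,4-trimethoxy-6-(2,4,6-trimethoxyphenoxy)phenoxy]benzene
Product: 36 5-[2,3,4-trihydroxy-6-(2,4,6-trihydroxyphenoxy)phenoxy]-2-[3,4,5-trihydroxy-2-(3,4,5-trihydroxyphenoxy)phenoxy]benzene-1,3-diol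
Conditions: BBr3 (excess), CH2Cl2, −78 °C → rt, Ar; then MeOH, 0 °C; degassed acidic work-up
Reagents that add atoms: none
Why: Lewis-acid dealkylation of aryl alkyl ethers; bromide attacks the methyl or ethyl carbon of each boron-complexed ether, whereas the diaryl ether bonds offer no sp3 carbon and stay intact. No base or oxidant is present, so the pyrogallol units should survive if air is excluded.

## Compound list

1 | 3,4,5-trimethoxybenzaldehyde | COc1cc(C=O)cc(OC)c1OC | starting material
2 | 2-bromo-3,4,5-trimethoxybenzaldehyde | COc1cc(C=O)c(Br)c(OC)c1OC | intermediate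
3 | 3,4,5-trimethoxyphenol | COc1cc(O)cc(OC)c1OC | starting material
4 | 3,4,5-trimethoxy-2-(3,4,5-trimethoxyphenoxy)benzaldehyde | O=Cc1cc(OC)c(OC)c(OC)c1Oc1cc(OC)c(OC)c(OC)c1 | intermediate
5 | 3,4,5-trimethoxy-2-(3,4,5-trimethoxyphenoxy)phenyl formate | O=COc1cc(OC)c(OC)c(OC)c1Oc1cc(OC)c(OC)c(OC)c1 | intermediate (not isolated)
6 | 3,4,5-trimethoxy-2-(3,4,5-trimethoxyphenoxy)phenol | Oc1cc(OC)c(OC)c(OC)c1Oc1cc(OC)c(OC)c(OC)c1 | intermediate
7 | bromoacetic acid | OC(=O)CBr | starting material
8 | 2-(ArO)acetic acid | OC(=O)COc1cc(OC)c(OC)c(OC)c1Oc1cc(OC)c(OC)c(OC)c1 | intermediate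
9 | 2-(ArO)acetyl chloride | ClC(=O)COc1cc(OC)c(OC)c(OC)c1Oc1cc(OC)c(OC)c(OC)c1 | intermediate
10 | ethoxyacetylene | CCOC#C | starting material
11 | (ArO)ketene, 2-(ArO)ethen-1-one | O=C=COc1cc(OC)c(OC)c(OC)c1Oc1cc(OC)c(OC)c(OC)c1 | intermediate (not isolated)
12 | racemic 4-(ArO)-3-ethoxycyclobut-2-en-1-one | CCOC1=CC(=O)C1Oc1cc(OC)c(OC)c(OC)c1Oc1cc(OC)c(OC)c(OC)c1 | intermediate
13 | (triisopropylsilyloxy)acetylene | C#CO[Si](C(C)C)(C(C)C)C(C)C | starting material
14 | (3Z)-4-(ArO)-3-ethoxybuta-1,3-dien-1-one | O=C=C/C(OCC)=C/Oc1cc(OC)c(OC)c(OC)c1Oc1cc(OC)c(OC)c(OC)c1 | intermediate (not isolated)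
15 | racemic 4-[(Z)-2-(ArO)-1-ethoxyethenyl]-3-(triisopropylsilyloxy)cyclobut-2-en-1-one | O=C1C=C(O[Si](C(C)C)(C(C)C)C(C)C)C1/C(OCC)=C/Oc1cc(OC)c(OC)c(OC)c1Oc1cc(OC)c(OC)c(OC)c1 | intermediate (not isolated)
16 | (3E,5Z)-6-(ArO)-5-ethoxy-3-(triisopropylsilyloxy)hexa-1,3,5-trien-1-one | O=C=C/C(O[Si](C(C)C)(C(C)C)C(C)C)=C\C(OCC)=C\Oc1cc(OC)c(OC)c(OC)c1Oc1cc(OC)c(OC)c(OC)c1 | intermediate (not isolated)
17 | racemic 6-(ArO)-5-ethoxy-3-(triisopropylsilyloxy)cyclohexa-2,4-dien-1-one | O=C1C=C(O[Si](C(C)C)(C(C)C)C(C)C)C=C(OCC)C1Oc1cc(OC)c(OC)c(OC)c1Oc1cc(OC)c(OC)c(OC)c1 | intermediate (not isolated)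
18 | 2-(ArO)-3-ethoxy-5-(triisopropylsilyloxy)phenol | CCOc1cc(O[Si](C(C)C)(C(C)C)C(C)C)cc(O)c1Oc1cc(OC)c(OC)c(OC)c1Oc1cc(OC)c(OC)c(OC)c1 | intermediate
19 | [4-(ArO)-3,5-diethoxyphenoxy]triisopropylsilane | CCOc1cc(O[Si](C(C)C)(C(C)C)C(C)C)cc(OCC)c1Oc1cc(OC)c(OC)c(OC)c1Oc1cc(OC)c(OC)c(OC)c1 | intermediate
20 | 4-(ArO)-3,5-diethoxyphenol | CCOc1cc(O)cc(OCC)c1Oc1cc(OC)c(OC)c(OC)c1Oc1cc(OC)c(OC)c(OC)c1 | intermediate
21 | 4-(ArO)-3,5-diethoxyphenyl N-isopropylcarbamate | CCOc1cc(OC(=O)NC(C)C)cc(OCC)c1Oc1cc(OC)c(OC)c(OC)c1Oc1cc(OC)c(OC)c(OC)c1 | intermediate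
22 | 4-(ArO)-3,5-diethoxyphenyl N-(tert-butyldimethylsilyl)-N-isopropylcarbamate | CCOc1cc(OC(=O)N(C(C)C)[Si](C)(C)C(C)(C)C)cc(OCC)c1Oc1cc(OC)c(OC)c(OC)c1Oc1cc(OC)c(OC)c(OC)c1 | intermediate (not isolated)
23 | 2-lithio derivative of 22 (lithium on the ring C carbon between the carbamate oxygen and an ethoxy group) | [Li]c1c(OC(=O)N(C(C)C)[Si](C)(C)C(C)(C)C)cc(OCC)c(Oc2cc(OC)c(OC)c(OC)c2Oc2cc(OC)c(OC)c(OC)c2)c1OCC | intermediate (not isolated)
24 | 4-(ArO)-3,5-diethoxy-2-(trimethylsilyl)phenyl N-(tert-butyldimethylsilyl)-N-isopropylcarbamate | C[Si](C)(C)c1c(OC(=O)N(C(C)C)[Si](C)(C)C(C)(C)C)cc(OCC)c(Oc2cc(OC)c(OC)c(OC)c2Oc2cc(OC)c(OC)c(OC)c2)c1OCC | intermediate (not isolated)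
25 | 4-(ArO)-3,5-diethoxy-2-(trimethylsilyl)phenyl N-isopropylcarbamate | C[Si](C)(C)c1c(OC(=O)NC(C)C)cc(OCC)c(Oc2cc(OC)c(OC)c(OC)c2Oc2cc(OC)c(OC)c(OC)c2)c1OCC | intermediate
26 | 4-(ArO)-3,5-diethoxy-2-(trimethylsilyl)phenol | C[Si](C)(C)c1c(O)cc(OCC)c(Oc2cc(OC)c(OC)c(OC)c2Oc2cc(OC)c(OC)c(OC)c2)c1OCC | intermediate (not isolated)
27 | 4-(ArO)-3,5-diethoxy-2-(trimethylsilyl)phenyl trifluoromethanesulfonate | C[Si](C)(C)c1c(OS(=O)(=O)C(F)(F)F)cc(OCC)c(Oc2cc(OC)c(OC)c(OC)c2Oc2cc(OC)c(OC)c(OC)c2)c1OCC | intermediate
28 | 5-bromo-1,2,3-trimethoxybenzene | COc1cc(Br)cc(OC)c1OC | starting material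
29 | 6-bromo-2,3,4-trimethoxybenzaldehyde | COc1cc(Br)c(C=O)c(OC)c1OC | intermediate
30 | 2,4,6-trimethoxyphenol | COc1cc(OC)c(O)c(OC)c1 | starting material
31 | 2,3,4-trimethoxy-6-(2,4,6-trimethoxyphenoxy)benzaldehyde | COc1cc(OC)c(Oc2cc(OC)c(OC)c(OC)c2C=O)c(OC)c1 | intermediate
32 | 2,3,4-trimethoxy-6-(2,4,6-trimethoxyphenoxy)phenyl formate | COc1cc(OC)c(Oc2cc(OC)c(OC)c(OC)c2OC=O)c(OC)c1 | intermediate (not isolated)
33 | 2,3,4-trimethoxy-6-(2,4,6-trimethoxyphenoxy)phenol | COc1cc(OC)c(Oc2cc(OC)c(OC)c(OC)c2O)c(OC)c1 | intermediate
34 | 4-(ArO)-3,5-diethoxy-1,2-didehydrobenzene (aryne) | CCOC1=CC#CC(OCC)=C1Oc1cc(OC)c(OC)c(OC)c1Oc1cc(OC)c(OC)c(OC)c1 | intermediate (not isolated)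
35 | 1,3-diethoxy-2-(ArO)-5-[2,3,4-trimethoxy-6-(2,4,6-trimethoxyphenoxy)phenoxy]benzene (rings A, B, D, E as trimethyl ethers, ring C as diethyl ether) | COc1cc(OC)c(Oc2cc(OC)c(OC)c(OC)c2Oc2cc(OCC)c(Oc3cc(OC)c(OC)c(OC)c3Oc3cc(OC)c(OC)c(OC)c3)c(OCC)c2)c(OC)c1 | intermediate
36 | 5-[2,3,4-trihydroxy-6-(2,4,6-trihydroxyphenoxy)phenoxy]-2-[3,4,5-trihydroxy-2-(3,4,5-trihydroxyphenoxy)phenoxy]benzene-1,3-diol | Oc1cc(O)c(Oc2cc(O)c(O)c(O)c2Oc2cc(O)c(Oc3cc(O)c(O)c(O)c3Oc3cc(O)c(O)c(O)c3)c(O)c2)c(O)c1 | target

## Step count and least certain steps

Total: 17 steps. Longest linear sequence: 14 steps (steps 1 to 12, then 16 and 17). Steps 13 to 15 form the three-step branch to 33.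

**Step 7 (key step).**
- Risk: the vinylogous-ester stabilisation of 12 slows ring opening, and the donor-substituted vinylketene 14 is a weak electrophile. It may reclose, dimerise or be captured by the product phenol (acylation of 18) faster than it is trapped by 13. At the upper end of the temperature range 13 can isomerise to a silylketene.
- Fallback (from 6, returning at 36): ring C is not built but bought, at the price of making the hindered ether by coupling. Copper-catalysed coupling of 6 with purchased 4-bromo-3,5-dimethoxybenzaldehyde (CuI, picolinic acid, K3PO4, DMSO, 110 °C), the para-formyl group assisting substitution at the doubly flanked carbon, should give 4-(ArO)-3,5-dimethoxybenzaldehyde F1. Peracid and then K2CO3/MeOH, as in step 3, convert it through 4-(ArO)-3,5-dimethoxyphenyl formate F2 into 4-(ArO)-3,5-dimethoxyphenol F3. Tf2O/pyridine gives 4-(ArO)-3,5-dimethoxyphenyl trifluoromethanesulfonate F4, which is coupled with 33 (Pd(OAc)2, 2-di-tert-butylphosphino-2',4',6'-triisopropylbiphenyl, K3PO4, toluene, 100 °C) to the tetradecamethyl ether of the target F5. BBr3 as in step 17 then gives 36.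

**Step 6.**
- Risk: ketene 11 may dimerise or polymerise before the only moderately nucleophilic ethoxyacetylene traps it, and the acidic, hydrolysis-prone enol ether 12 may degrade under amine base or on isolation.
- Fallback (from 9, returning at 19): the more nucleophilic alkyne 13 is used for both cycloadditions and the oxygens are then distinguished by hindrance. Et3N and 13 (2.2 equiv) in toluene, rt then 80 °C, should trap 11 as racemic 4-(ArO)-3-(triisopropylsilyloxy)cyclobut-2-en-1-one F6, which reacts on in the same flask with a second molecule of 13 to 2-(ArO)-3,5-bis(triisopropylsilyloxy)phenol F7. Bu4NF gives 2-(ArO)benzene-1,3,5-triol F8. One equivalent of i-Pr3SiCl/imidazole silylates the single hydroxyl not flanked by the aryloxy group to give 2-(ArO)-5-(triisopropylsilyloxy)benzene-1,3-diol F9. EtI/K2CO3 then gives 19.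

**Step 11.**
- Risk: lithiation may also occur at ring positions between two ether oxygens on rings D and E, and the carbamoyl group may migrate to carbon (anionic ortho-Fries shift) if the aryllithium warms before silylation.
- Fallback (from 20, returning at 27): the classical halogen route. NBS (1 equiv, CH2Cl2, −78 °C, cat. i-Pr2NH) should give 4-(ArO)-2-bromo-3,5-diethoxyphenol F10, and (Me3Si)2NH gives [4-(ArO)-2-bromo-3,5-diethoxyphenoxy]trimethylsilane F11. n-BuLi at −78 °C effects bromine–lithium exchange and O→C silyl migration to the lithium salt of 26, and Tf2O gives 27.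

**Step 16.**
- Risk: aryne 34 may be consumed by fluoride, solvent or adventitious proton sources before the hindered phenoxide of 33 adds, and the oxygen substituents on C4 and C5 may erode the regiochemical preference for C1.
- Fallback (from 20, returning at 35): the aryne is avoided altogether. Tf2O/pyridine gives 4-(ArO)-3,5-diethoxyphenyl trifluoromethanesulfonate F12, whose ortho positions are free, and palladium-catalysed C–O coupling with 33 (Pd(OAc)2, 2-di-tert-butylphosphino-2',4',6'-triisopropylbiphenyl, K3PO4, toluene, 100 °C) gives 35.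

**Step 17.**
- Risk: cleavage of the fourteen ethers may stop short, the ethyl ethers and chelated boron esters being the slowest, and the free pyrogallol units may be oxidised during isolation.
- Fallback (from 35, returning at 36): the crude product of the BBr3 treatment is not isolated but acetylated at once (Ac2O, pyridine) to the tetradecaacetate of the target F13. This is stable to air and silica, so it can be separated from partly alkylated material, which is resubmitted. Acid-catalysed methanolysis (HCl in MeOH, Ar) then releases 36 without any exposure to base.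

## Further compounds

F1 | step 7 | 4-(ArO)-3,5-dimethoxybenzaldehyde | COc1cc(C=O)cc(OC)c1Oc1cc(OC)c(OC)c(OC)c1Oc1cc(OC)c(OC)c(OC)c1
F2 | step 7 | 4-(ArO)-3,5-dimethoxyphenyl formate | COc1cc(OC=O)cc(OC)c1Oc1cc(OC)c(OC)c(OC)c1Oc1cc(OC)c(OC)c(OC)c1
F3 | step 7 | 4-(ArO)-3,5-dimethoxyphenol | COc1cc(O)cc(OC)c1Oc1cc(OC)c(OC)c(OC)c1Oc1cc(OC)c(OC)c(OC)c1
F4 | step 7 | 4-(ArO)-3,5-dimethoxyphenyl trifluoromethanesulfonate | COc1cc(OS(=O)(=O)C(F)(F)F)cc(OC)c1Oc1cc(OC)c(OC)c(OC)c1Oc1cc(OC)c(OC)c(OC)c1
F5 | step 7 | tetradecamethyl ether of the target | COc1cc(OC)c(Oc2cc(OC)c(OC)c(OC)c2Oc2cc(OC)c(Oc3cc(OC)c(OC)c(OC)c3Oc3cc(OC)c(OC)c(OC)c3)c(OC)c2)c(OC)c1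
F6 | step 6 | racemic 4-(ArO)-3-(triisopropylsilyloxy)cyclobut-2-en-1-one | O=C1C=C(O[Si](C(C)C)(C(C)C)C(C)C)C1Oc1cc(OC)c(OC)c(OC)c1Oc1cc(OC)c(OC)c(OC)c1
F7 | step 6 | 2-(ArO)-3,5-bis(triisopropylsilyloxy)phenol | Oc1cc(O[Si](C(C)C)(C(C)C)C(C)C)cc(O[Si](C(C)C)(C(C)C)C(C)C)c1Oc1cc(OC)c(OC)c(OC)c1Oc1cc(OC)c(OC)c(OC)c1
F8 | step 6 | 2-(ArO)benzene-1,3,5-triol | Oc1cc(O)c(Oc2cc(OC)c(OC)c(OC)c2Oc2cc(OC)c(OC)c(OC)c2)c(O)c1
F9 | step 6 | 2-(ArO)-5-(triisopropylsilyloxy)benzene-1,3-diol | Oc1cc(O[Si](C(C)C)(C(C)C)C(C)C)cc(O)c1Oc1cc(OC)c(OC)c(OC)c1Oc1cc(OC)c(OC)c(OC)c1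
F10 | step 11 | 4-(ArO)-2-bromo-3,5-diethoxyphenol | CCOc1cc(O)c(Br)c(OCC)c1Oc1cc(OC)c(OC)c(OC)c1Oc1cc(OC)c(OC)c(OC)c1
F11 | step 11 | [4-(ArO)-2-bromo-3,5-diethoxyphenoxy]trimethylsilane | CCOc1cc(O[Si](C)(C)C)c(Br)c(OCC)c1Oc1cc(OC)c(OC)c(OC)c1Oc1cc(OC)c(OC)c(OC)c1
F12 | step 16 | 4-(ArO)-3,5-diethoxyphenyl trifluoromethanesulfonate | CCOc1cc(OS(=O)(=O)C(F)(F)F)cc(OCC)c1Oc1cc(OC)c(OC)c(OC)c1Oc1cc(OC)c(OC)c(OC)c1
F13 | step 17 | tetradecaacetate of the target | CC(=O)Oc1cc(OC(C)=O)c(Oc2cc(OC(C)=O)c(OC(C)=O)c(OC(C)=O)c2Oc2cc(OC(C)=O)c(Oc3cc(OC(C)=O)c(OC(C)=O)c(OC(C)=O)c3Oc3cc(OC(C)=O)c(OC(C)=O)c(OC(C)=O)c3)c(OC(C)=O)c2)c(OC(C)=O)c1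
A1 | alternative 1 | pentameric tris-phenol with free hydroxyl on C4 of rings B, D and E and eleven methyl ethers | COc1cc(OC)c(Oc2cc(OC)c(O)c(OC)c2Oc2cc(OC)c(Oc3cc(OC)c(O)c(OC)c3Oc3cc(OC)c(O)c(OC)c3)c(OC)c2)c(OC)c1
A2 | alternative 1 | pentameric trialdehyde with formyl on C4 of rings B, D and E and eleven methyl ethers | COc1cc(OC)c(Oc2cc(OC)c(C=O)c(OC)c2Oc2cc(OC)c(Oc3cc(OC)c(C=O)c(OC)c3Oc3cc(OC)c(C=O)c(OC)c3)c(OC)c2)c(OC)c1
A3 | alternative 2 | 3,4,5-trimethoxy-2-(3,4,5-trimethoxyphenoxy)phenol (identical with 6) | Oc1cc(OC)c(OC)c(OC)c1Oc1cc(OC)c(OC)c(OC)c1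
A4 | alternative 2 | racemic 3,4-dimethoxy-4-(1-methoxyethenyl)-2-(3,4,5-trimethoxyphenoxy)cyclobut-2-en-1-one | C=C(OC)C1(OC)C(OC)=C(Oc2cc(OC)c(OC)c(OC)c2)C1=O
A5 | alternative 3 | pentamer with ring E as C3 free phenol, C4 benzyl ether and C5 ethyl ether, rings A to D as methyl ethers | COc1cc(OC)c(Oc2cc(OC)c(OC)c(OC)c2Oc2cc(OC)c(Oc3cc(OC)c(OC)c(OC)c3Oc3cc(O)c(OCc4ccccc4)c(OCC)c3)c(OC)c2)c(OC)c1
A6 | alternative 3 | ethynyl ether of the permethylated A–D tetramer (ethynyloxy on D2) | COc1cc(OC)c(Oc2cc(OC)c(OC)c(OC)c2Oc2cc(OC)c(Oc3cc(OC)c(OC)c(OC)c3OC#C)c(OC)c2)c(OC)c1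
A7 | alternative 3 | racemic 4-(benzyloxy)-3-ethoxycyclobut-2-en-1-one | O=C1C=C(OCC)C1OCc1ccccc1
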